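The pyranone C ring (O1–C2–C3–C4–C4a–C8a) has its carbonyl carbon C4 as a one-carbon bridge between A-ring carbon C4a and the C3=C2 unit. C4a has oxygen on both neighbours (O1 on C8a, the free OH on C5), so with OMe on C6, C7 and C8 the A ring is a mirror-symmetric 2-iodo-4,5,6-trimethoxyresorcinol whose two OH groups are interchangeable.
The 3'- and 5'-OH groups are released last from benzyl ethers. Before that, C4a–C4, C4–C3 and O1–C2 are cut together to give the iodoresorcinol, carbon monoxide (C4) and 3,5-bis(benzyloxy)-4-methoxyphenylacetylene (C3, C2 and ring B).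
The iodoresorcinol goes back to 1,2,3-trimethoxybenzene (4,6-dibromination, Br to Bpin to OH at both sites, iodination of the last C–H). The alkyne goes back to methyl 3,5-dihydroxy-4-methoxybenzoate (benzylation, ester to aldehyde, one-carbon homologation).
Rings A and B are bought as benzenes. Ring C is the only ring made, and it closes in the three-component step.
Key step: step 9

Remark on the chemistry: Gardenin E has no stereocentre and no stereogenic double bond, so it is achiral. The SMILES carries no descriptors and the route needs no stereocontrol.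

Step 1
Reactants: 1 1,2,3-trimethoxybenzene
Product: 2 1,5-dibromo-2,3,4-trimethoxybenzene
Conditions: NBS (2.1 equiv), MeCN, 0 °C to rt, dark
Reagents that add atoms: N-bromosuccinimide, O=C1CCC(=O)N1Br
Why: Twofold electrophilic aromatic bromination: C4 and C6 are each ortho to one outer methoxy group and para to the other, whereas C5 is activated only by the central methoxy group, which its neighbours twist out of conjugation, so both bromines should enter at the two equivalent outer positions and the deactivated dibromide should resist a third substitution.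

Step 2
Reactants: 2 1,5-dibromo-2,3,4-trimethoxybenzene
Product: 3 2,2'-(4,5,6-trimethoxy-1,3-phenylene)bis(4,4,5,5-tetramethyl-1,3,2-dioxaborolane)
Conditions: B2pin2 (2.6 equiv), PdCl2(dppf)·CH2Cl2 (5 mol %), KOAc (6 equiv), 1,4-dioxane, 90 °C
Reagents that add atoms: bis(pinacolato)diboron, CC1(C)OB(OC1(C)C)B1OC(C)(C)C(C)(C)O1
Why: Twofold Miyaura borylation: aryl bromides with a single ortho-methoxy group undergo oxidative addition and acetate-assisted transmetalation with the diboron reagent reliably, and the weak base KOAc holds back Suzuki-type homocoupling and protodeborylation.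

Step 3
Reactants: 3 2,2'-(4,5,6-trimethoxy-1,3-phenylene)bis(4,4,5,5-tetramethyl-1,3,2-dioxaborolane)
Product: 4 4,5,6-trimethoxybenzene-1,3-diol (4,5,6-trimethoxyresorcinol)
Conditions: 30% aq H2O2 (2.5 equiv), 1 M aq NaOH (2.2 equiv), THF, 0 °C, N2; acidic work-up
Reagents that add atoms: hydrogen peroxide, OO
Why: Oxidative ipso-hydroxylation of arylboronates: hydroperoxide adds to boron and the aryl group migrates from B to O at the same ring carbon, so both C–B bonds become C–OH, while a cold, brief, oxygen-free treatment spares the electron-rich resorcinol.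

Step 4
Reactants: 4 4,5,6-trimethoxybenzene-1,3-diol
Product: 5 2-iodo-4,5,6-trimethoxybenzene-1,3-diol
Conditions: NIS (1.0 equiv), MeCN, −30 °C to 0 °C, dark, N2
Reagents that add atoms: N-iodosuccinimide, O=C1CCC(=O)N1I
Why: Electrophilic aromatic iodination at the only ring C–H, which is ortho to both hydroxyls and para to the central methoxy group; exactly one equivalent of NIS at low temperature limits oxidation of the ring.

Step 5
Reactants: 6 methyl 3,5-dihydroxy-4-methoxybenzoate
Product: 7 methyl 3,5-bis(benzyloxy)-4-methoxybenzoate
Conditions: BnBr (2.4 equiv), K2CO3 (3 equiv), DMF, 60 °C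
Reagents that add atoms: benzyl bromide, BrCc1ccccc1
Why: Twofold Williamson ether synthesis (SN2 attack of the phenoxides on benzyl bromide); the methyl ester and the aryl methyl ether are inert to carbonate in DMF.

Step 6
Reactants: 7 methyl 3,5-bis(benzyloxy)-4-methoxybenzoate
Product: 8 [3,5-bis(benzyloxy)-4-methoxyphenyl]methanol
Conditions: LiAlH4 (1.2 equiv), THF, 0 °C to rt; H2O/aq NaOH work-up
Reagents that add atoms: none
Why: Hydride reduction of the ester to the primary benzylic alcohol; aryl benzyl and aryl methyl ethers are not touched by LiAlH4.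

Step 7
Reactants: 8 [3,5-bis(benzyloxy)-4-methoxyphenyl]methanol
Product: 9 3,5-bis(benzyloxy)-4-methoxybenzaldehyde
Conditions: activated MnO2 (10 equiv), CH2Cl2, rt
Reagents that add atoms: none
Why: Selective benzylic alcohol oxidation with activated manganese dioxide, which stops at the aldehyde and leaves the benzyl ethers intact.

Step 8
Reactants: 9 3,5-bis(benzyloxy)-4-methoxybenzaldehyde; 10 dimethyl (1-diazo-2-oxopropyl)phosphonate
Product: 11 1,3-bis(benzyloxy)-5-ethynyl-2-methoxybenzene
Conditions: 10 (1.3 equiv), K2CO3 (2 equiv), MeOH/THF, rt
Reagents that add atoms: none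
Why: Seyferth–Gilbert homologation in its Ohira–Bestmann form: methoxide removes the acetyl group of 10, the diazomethylphosphonate anion adds to the aldehyde in a Horner–Wadsworth–Emmons manner, and loss of dimethyl phosphate and N2 with a 1,2-hydrogen shift gives the terminal alkyne, whose CH carbon (the later C3) comes from 10, under conditions harmless to a non-enolisable aldehyde and to the ethers.

Step 9
Reactants: 5 2-iodo-4,5,6-trimethoxybenzene-1,3-diol; 11 1,3-bis(benzyloxy)-5-ethynyl-2-methoxybenzene; 12 carbon monoxide
Product: 15 2-[3,5-bis(benzyloxy)-4-methoxyphenyl]-5-hydroxy-6,7,8-trimethoxy-4H-chromen-4-one, via ynone 13 (not isolated), via enaminone 14 (not isolated)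
Conditions: 11 (1.2 equiv), PdCl2(dppf) (5 mol %), CO (10 bar), Et2NH/DMF (degassed, no copper), 80 °C, autoclave
Reagents that add atoms: diethylamine, CCNCC (enters intermediate 14 only and is expelled again on ring closure; no atom of it stays in 15)
Why: This is a carbonylative Sonogashira coupling with in situ annulation, the known palladium-catalysed three-component flavone synthesis from 2-iodophenols, terminal arylacetylenes and CO. Pd(0) inserts into the C–I bond of 5, migratory insertion of CO forms C4a–C4 (fast here, because an electron-rich, doubly ortho-substituted aryl group migrates readily), and amine-assisted alkynylation of the aroyl-palladium with 11 followed by reductive elimination forms C4–C3 and releases ynone 13. Diethylamine then adds reversibly to the β-carbon of the ynone to give the push–pull enaminone 14, and a neighbouring phenol oxygen attacks the same carbon and expels the amine, which forms O1–C2 and closes the pyranone by an addition–elimination equivalent to a 6-endo-dig closure. No stereocentre is created and the new C2=C3 bond is endocyclic, so no stereochemical question arises. Three selectivities are needed: CO uptake before alkynylation, secured by leaving out copper (slow alkynyl transfer to aryl-palladium) and working under CO pressure; 6-endo rather than 5-exo closure, secured because the amine makes the α-carbon a nucleophilic enamine position and leaves the β-carbon as the only electrophilic site for the phenol; and capture of the acyl-palladium by the alkyne rather than the amine, favoured by the two ortho substituents that screen the acyl carbon from the bulkier secondary amine. No choice between the two hydroxyls exists, since the mirror plane of 5 through C2 and C5 makes them equivalent, and the one left over becomes the hydrogen-bonded 5-OH.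

Step 10
Reactants: 15 2-[3,5-bis(benzyloxy)-4-methoxyphenyl]-5-hydroxy-6,7,8-trimethoxy-4H-chromen-4-one
Product: 16 Gardenin E (5-hydroxy-2-(3,5-dihydroxy-4-methoxyphenyl)-6,7,8-trimethoxy-4H-chromen-4-one)
Conditions: H2 (1 atm), 10% Pd/C, THF/MeOH, rt, stopped after uptake of two equivalents of H2
Reagents that add atoms: none
Why: Catalytic hydrogenolysis of the two benzylic C–O bonds, which at 1 atm over Pd/C cleave much faster than the conjugated, vinylogous-ester C2=C3 bond is saturated; the aryl methyl ethers and the chelated 5-OH are unaffected.

Compound list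
1 | 1,2,3-trimethoxybenzene | COc1cccc(OC)c1OC | starting material
2 | 1,5-dibromo-2,3,4-trimethoxybenzene | COc1c(Br)cc(Br)c(OC)c1OC | intermediate
3 | 2,2'-(4,5,6-trimethoxy-1,3-phenylene)bis(4,4,5,5-tetramethyl-1,3,2-dioxaborolane) | COc1c(B2OC(C)(C)C(C)(C)O2)cc(B2OC(C)(C)C(C)(C)O2)c(OC)c1OC | intermediate
4 | 4,5,6-trimethoxybenzene-1,3-diol | COc1c(O)cc(O)c(OC)c1OC | intermediate
5 | 2-iodo-4,5,6-trimethoxybenzene-1,3-diol | COc1c(O)c(I)c(O)c(OC)c1OC | intermediate
6 | methyl 3,5-dihydroxy-4-methoxybenzoate | COC(=O)c1cc(O)c(OC)c(O)c1 | starting material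
7 | methyl 3,5-bis(benzyloxy)-4-methoxybenzoate | COC(=O)c1cc(OCc2ccccc2)c(OC)c(OCc2ccccc2)c1 | intermediate
8 | [3,5-bis(benzyloxy)-4-methoxyphenyl]methanol | OCc1cc(OCc2ccccc2)c(OC)c(OCc2ccccc2)c1 | intermediate
9 | 3,5-bis(benzyloxy)-4-methoxybenzaldehyde | O=Cc1cc(OCc2ccccc2)c(OC)c(OCc2ccccc2)c1 | intermediate
10 | dimethyl (1-diazo-2-oxopropyl)phosphonate | CC(=O)C(=[N+]=[N-])P(=O)(OC)OC | starting material
11 | 1,3-bis(benzyloxy)-5-ethynyl-2-methoxybenzene | C#Cc1cc(OCc2ccccc2)c(OC)c(OCc2ccccc2)c1 | intermediate
12 | carbon monoxide | [C-]#[O+] | starting material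
13 | 3-[3,5-bis(benzyloxy)-4-methoxyphenyl]-1-(2,6-dihydroxy-3,4,5-trimethoxyphenyl)prop-2-yn-1-one | O=C(C#Cc1cc(OCc2ccccc2)c(OC)c(OCc2ccccc2)c1)c1c(O)c(OC)c(OC)c(OC)c1O | intermediate
14 | (E)-3-[3,5-bis(benzyloxy)-4-methoxyphenyl]-3-(diethylamino)-1-(2,6-dihydroxy-3,4,5-trimethoxyphenyl)prop-2-en-1-one (configurationally labile push–pull alkene) | CCN(CC)/C(c1cc(OCc2ccccc2)c(OC)c(OCc2ccccc2)c1)=C/C(=O)c1c(O)c(OC)c(OC)c(OC)c1O | intermediate
15 | 2-[3,5-bis(benzyloxy)-4-methoxyphenyl]-5-hydroxy-6,7,8-trimethoxy-4H-chromen-4-one | COc1c(OCc2ccccc2)cc(-c2cc(=O)c3c(O)c(OC)c(OC)c(OC)c3o2)cc1OCc1ccccc1 | intermediate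
16 | Gardenin E | COc1c(O)cc(-c2cc(=O)c3c(O)c(OC)c(OC)c(OC)c3o2)cc1O | target

Total step count: 10.
Longest linear sequence: 6 steps. Both branches have this length: steps 1–4, 9, 10 and steps 5–8, 9, 10.

Steps most likely to fail

1. Step 9 (key step). Oxidative addition and alkynyl transfer are slowed at a carbon flanked by two oxygens on a very electron-rich ring. Several processes could then overtake the annulation:
- reductive loss of iodine
- coupling without CO uptake
- interception of the acyl-palladium by diethylamine or by a phenoxide
- base-promoted oxidation of the free resorcinol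

The fallback uses no palladium and no CO, and builds ring C by aldol condensation and oxidative cyclisation. It sets out from diol 4 and aldehyde 9 and comes back at 15. Friedel–Crafts C-acetylation of 4 at its single free ring carbon (Ac2O, BF3·OEt2, 60 °C) should give 1-(2,6-dihydroxy-3,4,5-trimethoxyphenyl)ethan-1-one F1. Claisen–Schmidt condensation of this ketone with 9 (KOH, EtOH, rt) should give (E)-3-[3,5-bis(benzyloxy)-4-methoxyphenyl]-1-(2,6-dihydroxy-3,4,5-trimethoxyphenyl)prop-2-en-1-one F2. Oxidative cyclisation (catalytic I2, DMSO, 120 °C) then forms O1–C2 and the C2=C3 bond and delivers 15. The symmetry argument is kept, since either hydroxyl closes to the same flavone.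

2. Step 4. The N-iodo reagent may oxidise the pentaoxygenated ring instead of substituting it, and iodine may be lost under the influence of acid or light during isolation. The fallback replaces electrophilic substitution by directed ortho-metalation. It sets out from 4 and comes back at 5. Double protection (MOMCl, i-Pr2NEt, CH2Cl2, 0 °C to rt) should give 2,3,4-trimethoxy-1,5-bis(methoxymethoxy)benzene F3. Its only ring C–H lies between two coordinating acetal oxygens and should be lithiated cleanly (n-BuLi, THF, 0 °C). Quenching with I2 should give 2-iodo-4,5,6-trimethoxy-1,3-bis(methoxymethoxy)benzene F4, a robust storage form. Mild acid methanolysis (HCl, MeOH, 40 °C) would release 5 from it just before step 9.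

3. Step 2. The second borylation may stay incomplete, and protodehalogenation or protodeborylation on the crowded, electron-rich ring would give mono-functionalised material that is hard to remove. The peroxide step that follows also exposes a sensitive phenol to an oxidant. The fallback forms the C–O bonds directly, without boron or peroxide. It sets out from 2 and comes back at 4. Twofold palladium-catalysed C–O coupling with benzyl alcohol (Pd(OAc)2, RockPhos, Cs2CO3, toluene, 90 °C) should give 1,5-bis(benzyloxy)-2,3,4-trimethoxybenzene F5, which is stable and easy to purify. Hydrogenolysis (H2, Pd/C, EtOAc, rt) then releases 4 under neutral, reducing conditions.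

Further compounds
F1 | step 9 | 1-(2,6-dihydroxy-3,4,5-trimethoxyphenyl)ethan-1-one | CC(=O)c1c(O)c(OC)c(OC)c(OC)c1O
F2 | step 9 | (E)-3-[3,5-bis(benzyloxy)-4-methoxyphenyl]-1-(2,6-dihydroxy-3,4,5-trimethoxyphenyl)prop-2-en-1-one | O=C(/C=C/c1cc(OCc2ccccc2)c(OC)c(OCc2ccccc2)c1)c1c(O)c(OC)c(OC)c(OC)c1O
F3 | step 4 | 2,3,4-trimethoxy-1,5-bis(methoxymethoxy)benzene | COCOc1cc(OCOC)c(OC)c(OC)c1OC
F4 | step 4 | 2-iodo-4,5,6-trimethoxy-1,3-bis(methoxymethoxy)benzene | COCOc1c(I)c(OCOC)c(OC)c(OC)c1OC
F5 | step 2 | 1,5-bis(benzyloxy)-2,3,4-trimethoxybenzene | COc1c(OCc2ccccc2)cc(OCc2ccccc2)c(OC)c1OC
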